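## Retrosynthetic overview

1. Target 5 is an isomer of prostaglandin D2 (4): the C15 ketone and saturated C13–C14 come from the 15S allylic alcohol and 13E alkene by an internal 1,3-hydrogen shift.
2. 4 comes from prostaglandin H2 (3): the 11-ketone/9α-alcohol arises from the 9α,11α-peroxide bridge, opened with loss of H-11.
3. 3 comes from prostaglandin G2 (2), and 2 from arachidonic acid (1) plus two O2: the C11–O, O–C9, C8–C12 and C15–O bonds form in one radical cascade.
4. Ring order: the 1,2-dioxolane closes first (peroxyl radical onto C9), then the cyclopentane (C8 radical onto C12), giving the 2,3-dioxabicyclo[2.2.1]heptane. The O–O ring is then opened, so the cyclopentane is the only ring left in 4 and 5.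

Assumption: purified ovine COX-1 and recombinant human hematopoietic PGD synthase are bought and used as catalysts; arachidonic acid is the only carbon source.

## Route

Step 1
Reactants: 1 arachidonic acid
Product: 4 prostaglandin D2, via prostaglandin G2 2 (not isolated), via prostaglandin H2 3 (not isolated)
Conditions: ovine COX-1 holoenzyme (0.2 mol %, two portions), human hematopoietic PGD synthase (0.05 mol %), hydroquinone (1.1 equiv), GSH (5 mM, cofactor), O2 (1 atm), Tris-HCl buffer pH 8.0 (1 at 0.5 mM), 25 °C, 15 min; then pH 3.5, EtOAc, silica (EtOAc/hexane/AcOH)
Reagents that add atoms: dioxygen, O=O (two molecules are taken up; three of the four oxygen atoms stay in 4)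
Why: Cyclooxygenase reaction (enzyme-templated radical bis-dioxygenation with 5-exo/5-exo cyclization), then peroxidase reduction and a glutathione-assisted Kornblum–DeLaMare-type endoperoxide isomerization in the same pot: the active-site tyrosyl radical removes the 13-pro-S hydrogen, O2 adds at C11 (R), the 11-peroxyl radical closes onto C9 to form the dioxolane, the C8 radical closes onto C12 to form the cyclopentane with the two chains trans (8R, 12R) and the peroxide bridge on the α face (9S), a second O2 is taken up at C15 (S), hydroquinone reduces the 15-hydroperoxide of 2 at the peroxidase site, and the PGD synthase removes H-11 as the O–O bond breaks so that only the 11-ketone/9α-alcohol forms; the enzyme pocket enforces the trans ring substitution and the single enantiomer, which the free-solution radical cascade (cis chains, racemic) does not give.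

Step 2
Reactants: 4 prostaglandin D2
Product: 5 13,14-dihydro-15-keto-prostaglandin D2
Conditions: [Rh(COD)(MeCN)2]BF4 (5 mol %), 1,3,5-triaza-7-phosphaadamantane (10 mol %), KH2PO4/K2HPO4 buffer pH 7.0/THF 4:1, degassed, Ar, 23 °C, 4 h; then pH 3.5, EtOAc, silica
Reagents that add atoms: none
Why: Transition-metal-catalysed redox isomerization of a secondary allylic alcohol (net 1,3-hydrogen shift, atom-neutral, no by-product), a known reaction class not yet tested on this substrate: the C15 alkoxide on monovalent rhodium undergoes β-hydride elimination and the hydride returns to C13 of the still metal-bound enone before the rhodium enolate is protonated, so the isolated 5Z alkene, the non-allylic 9α-OH and the C11 ketone are not engaged, no new stereocenter arises (C15 becomes sp2), and the neutral ambient conditions spare the β-ketol and leave C12 in its thermodynamically preferred trans relationship to C8.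

## Compound list

1 | arachidonic acid, (5Z,8Z,11Z,14Z)-icosa-5,8,11,14-tetraenoic acid | CCCCC/C=C\C/C=C\C/C=C\C/C=C\CCCC(=O)O | starting material
2 | prostaglandin G2, 9α,11α-epidioxy-15S-hydroperoxy-prosta-5Z,13E-dienoic acid | CCCCC[C@H](OO)/C=C/[C@H]1[C@H]2C[C@H](OO2)[C@@H]1C/C=C\CCCC(=O)O | intermediate
3 | prostaglandin H2, 9α,11α-epidioxy-15S-hydroxy-prosta-5Z,13E-dienoic acid | CCCCC[C@H](O)/C=C/[C@H]1[C@H]2C[C@H](OO2)[C@@H]1C/C=C\CCCC(=O)O | intermediate
4 | prostaglandin D2, 9α,15S-dihydroxy-11-oxo-prosta-5Z,13E-dienoic acid | CCCCC[C@H](O)/C=C/[C@H]1C(=O)C[C@H](O)[C@@H]1C/C=C\CCCC(=O)O | intermediate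
5 | 13,14-dihydro-15-keto-prostaglandin D2, (Z)-7-[(1R,2R,5S)-5-hydroxy-3-oxo-2-(3-oxooctyl)cyclopentyl]hept-5-enoic acid | CCCCCC(=O)CC[C@H]1C(=O)C[C@H](O)[C@@H]1C/C=C\CCCC(=O)O | target

## Step count and risks

Total step count: 2. Longest linear sequence: 2.

The route has only two steps, so the two enzymatic stages of step 1 are ranked separately, followed by step 2.

Step 1, oxygenation and cyclization stage (1 to 3). COX-1 inactivates itself after roughly a thousand turnovers, thiol/quinone cross-talk can starve the peroxidase cycle, and 11-HETE, 15-HETE and HHT compete. The fallback sets out from 1 and comes back at 4 by uncoupling the cascade. Oxygenate 1 with a large excess of crude ram seminal vesicle microsomes and hydroquinone under O2 with no glutathione in the pot, so the glutathione-dependent microsomal isomerases stay idle. Stop after 2 min by extraction into cold ether at pH 3.5, purify prostaglandin H2 (3) on silica at −20 °C, and only then expose it to the PGD synthase and GSH in a second pot to reach 4. This way makes no compound outside the list: none F0.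

Step 1, endoperoxide isomerization stage (3 to 4). Compound 3 lives only minutes in buffer and opens spontaneously mainly toward the C9 ketone (PGE2) and to HHT, so any lag of the synthase erodes the regiochemistry. The fallback sets out from 1 and comes back at 5; it gives up regioselective opening of the peroxide and differentiates the two ring oxygens afterwards. Run the oxygenation of 1 without the synthase and quench with SnCl2, which reduces the peroxide bridge to the 9α,11α-diol prostaglandin F2α F1. Isomerize its allylic alcohol with the rhodium catalyst of step 2 to 13,14-dihydro-15-keto-prostaglandin F2α F2. Then oxidize with CrO3/H2SO4 in acetone at −30 °C. In PGF-type 9,11-diols chromic acid at low temperature favours the 11α-OH (trans to its neighbouring chain) over the 9α-OH (cis to the C8 chain); this selectivity is from memory of the classical entry to D-type prostaglandins and is only moderate. Separate 5 from its 9-keto isomer by chromatography.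

Step 2. The carboxylate may bind the cationic rhodium, a rhodium hydride could move the 13-ene toward C12 or touch the 5Z alkene, and the β-ketol can dehydrate to J-type enones if the reaction is slow. The fallback sets out from 4 and comes back at 5, replacing the internal hydrogen shift with two separate redox events. Oxidize the allylic 15-OH selectively with DDQ in dioxane at 23 °C to 15-keto-prostaglandin D2 F3; the saturated 9α-OH is inert. Then reduce the enone C=C alone with Bu3SnH/AcOH and catalytic Pd(PPh3)4 (zerovalent palladium) in THF at 23 °C, which leaves the isolated 5Z alkene and both ketones untouched.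

Further compounds
F0 | step 1 | none | none
F1 | step 1 | prostaglandin F2α | CCCCC[C@H](O)/C=C/[C@H]1[C@H](O)C[C@H](O)[C@@H]1C/C=C\CCCC(=O)O
F2 | step 1 | 13,14-dihydro-15-keto-prostaglandin F2α | CCCCCC(=O)CC[C@H]1[C@H](O)C[C@H](O)[C@@H]1C/C=C\CCCC(=O)O
F3 | step 2 | 15-keto-prostaglandin D2 | CCCCCC(=O)/C=C/[C@H]1C(=O)C[C@H](O)[C@@H]1C/C=C\CCCC(=O)O
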